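**Assumption:** Prosogerin D is 7-hydroxy-6-methoxy-2-(3,4,5-trimethoxyphenyl)-4H-chromen-4-one, a flavone. The SMILES has no stereocenters, so "single enantiomer" does not apply. Nothing needs to be set or protected stereochemically, and the only isomer issue is the E-geometry of the intermediate chalcone, which is irrelevant after cyclization.

## Retrosynthetic overview
1. The flavone C-ring (pyran-4-one) comes from oxidative cyclization of a 2'-hydroxychalcone. This forms the C2–O1 bond and the C2=C3 double bond.
2. The chalcone comes from a Claisen–Schmidt aldol condensation of 2',4'-dihydroxy-5'-methoxyacetophenone with 3,4,5-trimethoxybenzaldehyde. This forms the C2=C3 enone unit.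
3. The A-ring substitution (6-OMe, 7-OH) is already present in the commercial acetophenone, so the 7-OH is carried through unprotected. The only ring formed is the pyranone C-ring.

## Route

**Step 1**
Reactants: **1** 1-(2,4-dihydroxy-5-methoxyphenyl)ethan-1-one; **2** 3,4,5-trimethoxybenzaldehyde
Product: **3** (E)-1-(2,4-dihydroxy-5-methoxyphenyl)-3-(3,4,5-trimethoxyphenyl)prop-2-en-1-one (2'-hydroxychalcone)
Conditions: 50% aq. KOH (about 5 equiv), EtOH, rt, 24–48 h; then 2 M HCl to pH ~2
Reagents that add atoms: none (KOH is a catalyst/base and is removed on acidification; only the carbon skeleton of 1 and 2 is joined, with loss of H2O)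
Why: Claisen–Schmidt condensation. The acetophenone methyl enolizes even as the bis-phenolate, and the non-enolizable aldehyde 2 cannot self-condense. Dehydration gives the conjugated E-enone, stabilized by the 2'-OH···O=C hydrogen bond. No stereocenter is formed.

**Step 2**
Reactants: **3** chalcone
Product: **4** Prosogerin D (7-hydroxy-6-methoxy-2-(3,4,5-trimethoxyphenyl)chromen-4-one)
Conditions: I2 (0.1–0.2 equiv), DMSO, 130 °C, 1–3 h; then aq. Na2S2O3 workup
Reagents that add atoms: none (I2 is catalytic, and DMSO is the terminal oxidant, leaving as Me2S and H2O)
Why: I2/DMSO oxidative cyclization. The 2'-OH adds to the enone (oxa-Michael) to give the flavanone. Iodination at C3 and elimination of HI, with I2 regenerated by DMSO, then gives the C2=C3 flavone double bond. The product is planar and achiral, so the transient C2 stereocenter of the flavanone is lost. The free 7-OH and the aryl methyl ethers survive.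

## Final checks
- **Target match:** The A ring carries 6-OMe and 7-OH. These come from 5'-OMe and 4'-OH of 1, with C8a from C2'–O and C4a from C1'. The B ring is 3,4,5-(OMe)3, and the C ring is a 2-aryl-chromen-4-one. The formula is C18H16O7, which equals chalcone C18H18O7 minus H2, as expected for the oxidative cyclization.
- **Atom accounting:** 1 (C9H10O4) + 2 (C10H12O4) − H2O gives 3 (C18H18O7). 3 − 2 H gives 4 (C18H16O7).
- **Functional-group survival:** Free phenols tolerate both the basic condensation and I2/DMSO. Aryl methyl ethers are inert to both. Iodination of the electron-rich A ring is minimized by using catalytic I2.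
- **Stereochemistry:** There are no stereocenters in the target, and none are left undefined.

## Compound list
1 | 1-(2,4-dihydroxy-5-methoxyphenyl)ethanone | CC(=O)c1cc(OC)c(O)cc1O | starting material
2 | 3,4,5-trimethoxybenzaldehyde | COc1cc(C=O)cc(OC)c1OC | starting material
3 | (E)-2',4'-dihydroxy-3,4,5,5'-tetramethoxychalcone | COc1cc(/C=C/C(=O)c2cc(OC)c(O)cc2O)cc(OC)c1OC | intermediate
4 | Prosogerin D | COc1cc2c(=O)cc(-c3cc(OC)c(OC)c(OC)c3)oc2cc1O | target

## Totals
Total steps: 2. Longest linear sequence: 2.

## Three steps most likely to fail, with fallbacks
1. **Step 1 (Claisen–Schmidt on the unprotected diphenol):** The bis-phenolate is a poor enolate, so conversion may be low. Fallback: change the approach to a protected route. Selectively MOM-protect the 4-OH of 1, run the condensation and I2/DMSO cyclization, then remove MOM with HCl/MeOH. Alternatively, use Baker–Venkataraman: aroylate the 2-OH with 3,4,5-trimethoxybenzoyl chloride, rearrange with base to the 1,3-diketone, and cyclodehydrate with H2SO4/AcOH.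
2. **Step 2 (I2/DMSO cyclization):** The reaction may stall at the flavanone, or iodinate the A ring (C8) or give other over-oxidation. Fallback: cyclize the chalcone to the flavanone with NaOAc/EtOH at reflux, then dehydrogenate with catalytic Pd(TFA)2/DMSO/O2 or with I2/Ac2O. Alternatively, use the Baker–Venkataraman diketone cyclodehydration above.
3. **Sourcing and regiochemistry of acetophenone 1:** If 1 is not available, or a mixture of acetylation isomers is obtained, make it from 4-methoxybenzene-1,3-diol, which acylates at C6 (ortho to one OH and para to the other). Fallback: use a different approach to the same ketone, a Houben–Hoesch reaction of that diol with MeCN/ZnCl2/HCl followed by hydrolysis, in place of the Friedel–Crafts acetylation with AcOH/BF3·Et2O.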